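Take the products of the grey run together and treat them, as one does at the bench, as a single first-order climb towards the whole charge.

- grey: starting material 0.095 M; protic impurity 0.019 M; run made earlier
- flask: starting material 0.19 M; protic impurity 0.0190 M; time 15 d

grey run (percent of the starting material charged)

| time / d | target / % | isomer of the product / % |
|---|---|---|
| 0.417 | 10.0 | 4.5 |
| 0.833 | 15.5 | 11.7 |
| 1.25 | 21.2 | 20.3 |
| 1.67 | 23.1 | 26.2 |
| 2.00 | 27.4 | 31.1 |
| 2.50 | 30.2 | 36.9 |
| 3.00 | 32.0 | 39.6 |

(scatter of a reading: 1 percentage point)

1. why nothing more happens at 15 d, or that something still does (all of the starting material has reacted / forward and back rates have come level / it is still moving)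
2. target at 15 d, in percent of the starting material charged
3. isomer of the product at 15 d, in percent of the starting material charged

- a reading or a percentage of target counts all its forms, free or not
- the reaction counts as stopped when no species that holds the starting material changes by six tenths of a point or more over the second half of the time

The last grey reading sums to 71.6%, which gives a half-life of 1.65 d. The flask runs 15 d, or 9.09 such half-lives, so the rule calls it finished: we expect the starting material to have reacted to the last.

But the rule assumes that the whole charge can reach product. Our own guess is that each protic impurity removes one starting material, the way an irreversible inhibitor titrates an enzyme. The ratio of the charges then sets a limit: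

ceiling = 1 − [protic impurity]/[starting material] = 90.0%

This ceiling, the share of the charge left after the impurity has taken its equal number, is 80.0% for the grey run. The grey sum still stands below that, so those readings leave the guess untested. Splitting the flask's ceiling by the last grey reading of isomer over target, 1.24, we reckon 40.2% target and 49.8% isomer of the product.

The forecast differs: forward and back rates have come level, 41% target and 59% isomer of the product, on the ground that “Equilibrium is independent of concentration”. Its two numbers add to the whole charge, ours to the ceiling.

The flask gives: all of the starting material has reacted, 39.1% target, 50.9% isomer of the product.

    starting material → intermediate A (k = 0.0892 /h)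
    intermediate A → target (k = 0.0524 /h)
    intermediate A → intermediate B (k = 0.102 /h)
    intermediate B → target (k = 0.0373 /h)
    starting material + target ⇌ idle adduct, settled at all times (K = 16.2 /M)
    target ⇌ isomer of the product (K = 1.30, k = 0.205 /h)
    starting material + protic impurity → quenched substrate (k = 4.43 /M/h)

These add to 90.0%, the ceiling of 90.0%. The missing part stands as 10.0% quenched substrate, and the protic impurity, limiting reagent of that side reaction, is down to 0.020% of its own charge. Within the sum, this flask holds 39.1% target and not the 90.0% of the run without isomerisation, because target turns into isomer of the product and back. The neighbour flask, with 0.0047 M protic impurity, has a ceiling of 97.5%; it ends with 42.4% target and 55.1% isomer of the product, 97.5% together, beside 2.47% quenched substrate.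

The earlier runs and the new flask come from a simulation with made-up constants; scatter was added.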